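The target is genistein joined through C3' to C8'' of apigenin. Everything rests on excising C2 of the isoflavone pyranone (ring C), an unsubstituted methine flanked only by O1 and C3. This leads back to a benzyl 2,4,6-trihydroxyphenyl ketone. The acyl ring (future ring A) has two interchangeable ortho hydroxyls, so closure through either gives the same 5,7-dihydroxy pattern. In one operation the formyl carbon of DMF is joined to the benzylic CH2 (C2–C3) and to a phenol oxygen (O1–C2) of the unprotected heptaphenol, leaving no deprotection. That ketone arises from Suzuki union of 8-iodoapigenin trimethyl ether with an arylacetate boronate, acylation of phloroglucinol and one exhaustive demethylation.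

Key step: step 8

Assumption: the target contains no stereocentre and its SMILES gives no descriptor for the C3'–C8'' biaryl axis, so no stereocontrol is planned.
Locants: unprimed = isoflavone chromenone, single prime = isoflavone ring B, double prime = flavone chromenone, triple prime = flavone ring B.

Step 1
Reactants: 1 apigenin (5,7-dihydroxy-2-(4-hydroxyphenyl)-4H-chromen-4-one)
Product: 2 apigenin trimethyl ether (5,7-dimethoxy-2-(4-methoxyphenyl)-4H-chromen-4-one)
Conditions: Me2SO4 (excess), K2CO3, acetone, reflux
Reagents that add atoms: dimethyl sulfate, COS(=O)(=O)OC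
Why: Williamson-type O-methylation caps all three phenols, and excess reagent with prolonged reflux is used because the hydrogen-bonded 5-OH reacts last.

Step 2
Reactants: 2 apigenin trimethyl ether
Product: 3 8-iodo-5,7-dimethoxy-2-(4-methoxyphenyl)-4H-chromen-4-one
Conditions: I2 (1.05 equiv), CF3CO2Ag, CH2Cl2, 0 °C to rt, dark
Reagents that add atoms: iodine, II
Why: Electrophilic aromatic iodination by the hypoiodite formed in situ hits the dimethoxylated ring A, and once the 5-oxygen is alkylated it goes to C8 (between 7-OMe and O1) rather than to C6 (squeezed between two methoxy groups), the known preference of 5,7-dimethoxyflavones.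

Step 3
Reactants: 4 3-bromo-4-methoxyphenylacetic acid
Product: 5 methyl 2-(3-bromo-4-methoxyphenyl)acetate
Conditions: MeOH, H2SO4 (cat.), reflux
Reagents that add atoms: methanol, CO
Why: Fischer esterification masks the acid so that the boronate of the next step can be made and purified as a neutral compound.

Step 4
Reactants: 5 methyl 2-(3-bromo-4-methoxyphenyl)acetate
Product: 6 methyl 2-[4-methoxy-3-(4,4,5,5-tetramethyl-1,3,2-dioxaborolan-2-yl)phenyl]acetate
Conditions: B2pin2, PdCl2(dppf) (3 mol %), KOAc, 1,4-dioxane, 90 °C
Reagents that add atoms: bis(pinacolato)diboron, CC1(C)OB(OC1(C)C)B1OC(C)(C)C(C)(C)O1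
Why: Miyaura borylation of an aryl bromide uses only the weak base KOAc, which leaves the ester and its acidic benzylic CH2 untouched.

Step 5
Reactants: 3 8-iodo-5,7-dimethoxy-2-(4-methoxyphenyl)-4H-chromen-4-one; 6 methyl 2-[4-methoxy-3-(4,4,5,5-tetramethyl-1,3,2-dioxaborolan-2-yl)phenyl]acetate
Product: 8 2-{3-[5,7-dimethoxy-2-(4-methoxyphenyl)-4-oxo-4H-chromen-8-yl]-4-methoxyphenyl}acetic acid, via biaryl methyl ester 7 (not isolated)
Conditions: Pd(OAc)2 (5 mol %), SPhos (10 mol %), K3PO4, 1,4-dioxane/H2O, 90 °C; then LiOH, H2O, 25 °C; then 1 M HCl to pH 2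
Reagents that add atoms: lithium hydroxide, [Li+].[OH-]
Why: Suzuki–Miyaura coupling with a bulky biarylphosphine suits a biaryl with three ortho substituents, boron sits on the less hindered ring that is less prone to protodeboronation, and the ester, already attacked in part by hot aqueous phosphate, is saponified to completion in the same pot so that ester cleavage does not depend on the later BBr3 step.

Step 6
Reactants: 8 2-{3-[5,7-dimethoxy-2-(4-methoxyphenyl)-4-oxo-4H-chromen-8-yl]-4-methoxyphenyl}acetic acid; 9 phloroglucinol (anhydrous, 2 equiv)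
Product: 10 2-{3-[5,7-dimethoxy-2-(4-methoxyphenyl)-4-oxo-4H-chromen-8-yl]-4-methoxyphenyl}-1-(2,4,6-trihydroxyphenyl)ethanone
Conditions: BF3·OEt2 (solvent), 80 °C, Ar; then ice-water, EtOAc; SiO2
Reagents that add atoms: none
Why: Friedel–Crafts C-acylation of phloroglucinol by a BF3-activated arylacetic acid is the standard entry to 2,4,6-trihydroxydeoxybenzoins and stops after one acyl group, while the four retained methyl ethers keep 8 soluble, let surplus 9 be removed by chromatography before the one-carbon step, and block any Wessely–Moser drift of the 8-aryl flavone to its 6-aryl isomer.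

Step 7
Reactants: 10 2-{3-[5,7-dimethoxy-2-(4-methoxyphenyl)-4-oxo-4H-chromen-8-yl]-4-methoxyphenyl}-1-(2,4,6-trihydroxyphenyl)ethanone
Product: 11 2-{3-[5,7-dihydroxy-2-(4-hydroxyphenyl)-4-oxo-4H-chromen-8-yl]-4-hydroxyphenyl}-1-(2,4,6-trihydroxyphenyl)ethanone
Conditions: BBr3 (12 equiv), CH2Cl2, −78 °C to 40 °C; then ice-water, filtration of the precipitate
Reagents that add atoms: none
Why: Lewis-acid ether cleavage (O–B complexation, then SN2 attack of bromide on methyl) removes all four aryl methyl ethers at or below 40 °C, well away from the hot protic media that trigger Wessely–Moser isomerisation or dibenzofuran formation across the 4'-OH/7''-OH pair, and it leaves only volatile or water-soluble by-products.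

Step 8
Reactants: 11 2-{3-[5,7-dihydroxy-2-(4-hydroxyphenyl)-4-oxo-4H-chromen-8-yl]-4-hydroxyphenyl}-1-(2,4,6-trihydroxyphenyl)ethanone
Product: 13 target, 8-[5-(5,7-dihydroxy-4-oxo-4H-chromen-3-yl)-2-hydroxyphenyl]-5,7-dihydroxy-2-(4-hydroxyphenyl)-4H-chromen-4-one, via enaminone 12 (not isolated)
Conditions: BF3·OEt2 (8 equiv), dry DMF, 10 to 50 °C; MsCl (4 equiv) in DMF, 75 °C; then 0.5 M aq. HCl, 60 °C; Sephadex LH-20 (MeOH)
Reagents that add atoms: N,N-dimethylformamide, CN(C)C=O
Why: MsCl converts DMF into an O-sulfonylated Vilsmeier-type iminium salt, while BF3 locks the ketone and one ortho hydroxyl of 11 into a difluoroboron chelate that acidifies the benzylic CH2, so the derived enol attacks the iminium carbon and loss of methanesulfonic acid gives enaminone 12 (bond C2–C3). The second ortho hydroxyl of the acyl ring then adds to the aminomethine carbon and dimethylamine is expelled, an oxa-Michael addition–elimination in which the attacked C2=C3 bond lies inside the forming six-membered ring (6-endo-trig), creating O1–C2 and pyranone ring C. The closest known reaction type is the Vilsmeier-type one-carbon cyclisation of unprotected 2-hydroxydeoxybenzoins with BF3·OEt2/DMF/MsCl, established for 2,4,6-trihydroxyphenyl hydroxybenzyl ketones of the genistein series. No stereocentre is formed and the biaryl axis is untouched. The selectivity needed is carbon attack at the benzylic position rather than formylation of the four phenolic rings or sulfonylation of oxygen: the chelated enol is the strongest carbon nucleophile present, both phloroglucinol-derived rings are deactivated by a boron-chelated carbonyl group (C4''=O with 5''-OH in the flavone), the two monophenol rings are too weakly activated for a DMF-derived iminium ion, and without base the phenols are not sulfonylated, any formate esters falling off in the acidic work-up. Which ortho hydroxyl closes is irrelevant because rotation about the aryl–carbonyl bond interchanges them, so a single constitutional isomer should result.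

Compound list
1 | apigenin | O=c1cc(-c2ccc(O)cc2)oc2cc(O)cc(O)c12 | starting material
2 | apigenin trimethyl ether, 5,7-dimethoxy-2-(4-methoxyphenyl)-4H-chromen-4-one | O=c1cc(-c2ccc(OC)cc2)oc2cc(OC)cc(OC)c12 | intermediate
3 | 8-iodo-5,7-dimethoxy-2-(4-methoxyphenyl)-4H-chromen-4-one | COc1cc(OC)c2c(=O)cc(-c3ccc(OC)cc3)oc2c1I | intermediate
4 | 3-bromo-4-methoxyphenylacetic acid | COc1ccc(CC(=O)O)cc1Br | starting material
5 | methyl 2-(3-bromo-4-methoxyphenyl)acetate | COC(=O)Cc1ccc(OC)c(Br)c1 | intermediate
6 | methyl 2-[4-methoxy-3-(4,4,5,5-tetramethyl-1,3,2-dioxaborolan-2-yl)phenyl]acetate | COC(=O)Cc1ccc(OC)c(B2OC(C)(C)C(C)(C)O2)c1 | intermediate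
7 | biaryl methyl ester, methyl 2-{3-[5,7-dimethoxy-2-(4-methoxyphenyl)-4-oxo-4H-chromen-8-yl]-4-methoxyphenyl}acetate (not isolated) | COC(=O)Cc1ccc(OC)c(-c2c(OC)cc(OC)c3c(=O)cc(-c4ccc(OC)cc4)oc23)c1 | intermediate
8 | 2-{3-[5,7-dimethoxy-2-(4-methoxyphenyl)-4-oxo-4H-chromen-8-yl]-4-methoxyphenyl}acetic acid | O=C(O)Cc1ccc(OC)c(-c2c(OC)cc(OC)c3c(=O)cc(-c4ccc(OC)cc4)oc23)c1 | intermediate
9 | phloroglucinol | Oc1cc(O)cc(O)c1 | starting material
10 | 2-{3-[5,7-dimethoxy-2-(4-methoxyphenyl)-4-oxo-4H-chromen-8-yl]-4-methoxyphenyl}-1-(2,4,6-trihydroxyphenyl)ethanone | O=C(Cc1ccc(OC)c(-c2c(OC)cc(OC)c3c(=O)cc(-c4ccc(OC)cc4)oc23)c1)c1c(O)cc(O)cc1O | intermediate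
11 | 2-{3-[5,7-dihydroxy-2-(4-hydroxyphenyl)-4-oxo-4H-chromen-8-yl]-4-hydroxyphenyl}-1-(2,4,6-trihydroxyphenyl)ethanone (heptahydroxy deoxybenzoin, key-step precursor) | O=C(Cc1ccc(O)c(-c2c(O)cc(O)c3c(=O)cc(-c4ccc(O)cc4)oc23)c1)c1c(O)cc(O)cc1O | intermediate
12 | enaminone, 3-(dimethylamino)-2-{3-[5,7-dihydroxy-2-(4-hydroxyphenyl)-4-oxo-4H-chromen-8-yl]-4-hydroxyphenyl}-1-(2,4,6-trihydroxyphenyl)prop-2-en-1-one (not isolated; drawn boron-free, push-pull alkene of unfixed geometry) | CN(C)C=C(c1ccc(O)c(-c2c(O)cc(O)c3c(=O)cc(-c4ccc(O)cc4)oc23)c1)C(=O)c1c(O)cc(O)cc1O | intermediate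
13 | CNP0142623.0, 8-[5-(5,7-dihydroxy-4-oxo-4H-chromen-3-yl)-2-hydroxyphenyl]-5,7-dihydroxy-2-(4-hydroxyphenyl)-4H-chromen-4-one | O=c1c(-c2ccc(O)c(-c3c(O)cc(O)c4c(=O)cc(-c5ccc(O)cc5)oc34)c2)coc2cc(O)cc(O)c12 | target

Total step count: 8
Longest linear sequence: 6 steps (1 → 2 → 3 → 8 → 10 → 11 → 13; the branch 4 → 5 → 6 → 8 → 10 → 11 → 13 is equally long)

Steps most likely to fail

Step 8. The iminium salt may be consumed by O- and C-formylation spread over seven free phenols. The multiply boron-chelated substrate may also stay out of solution, so that enaminone formation stalls. The fallback sets out from 10 and closes the pyranone while four phenols are still methylated. BF3·OEt2, DMF and MsCl then act on a substrate that carries only the three phenols of the acyl ring, the best documented case of this cyclisation. This should give 5,7-dihydroxy-3-{3-[5,7-dimethoxy-2-(4-methoxyphenyl)-4-oxo-4H-chromen-8-yl]-4-methoxyphenyl}-4H-chromen-4-one F1. Exhaustive ether cleavage of this compound with BBr3 in CH2Cl2 comes back to the route at 13. The step count is unchanged, at the price of ending with a deprotection.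

Step 5. Transmetalation onto the arylpalladium centre at C8'', flanked by the 7''-methoxy group and O1'', may be slow. Protodeboronation of the boronate and hydrodeiodination of the iodide could then take over. The fallback sets out from 3 and 5 and exchanges the roles of the partners. Miyaura borylation of 3 (B2pin2, PdCl2(dppf), KOAc, DMSO, 80 °C) should give 5,7-dimethoxy-2-(4-methoxyphenyl)-8-(4,4,5,5-tetramethyl-1,3,2-dioxaborolan-2-yl)-4H-chromen-4-one F2. This is used in excess against bromide 5 (Pd(OAc)2, SPhos, K3PO4, toluene/H2O), so that oxidative addition takes place on the less hindered ring. The ester 7 so formed is saponified with LiOH, and the route is rejoined at 8. Step 4 is then no longer needed.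

Step 7. Ether cleavage may stop part-way, because the three free phenols are turned at once into borate esters that drop out of CH2Cl2. This would leave partly methylated material that is hard to separate. The fallback sets out from 8 and moves the deprotection ahead of the acylation. BBr3 acts on the phenol-free acid 8 and should give 2-{3-[5,7-dihydroxy-2-(4-hydroxyphenyl)-4-oxo-4H-chromen-8-yl]-4-hydroxyphenyl}acetic acid F3, which can be purified by bicarbonate extraction. This acid then acylates phloroglucinol 9 in BF3·OEt2 at the lowest workable temperature, since 5''-OH is now free and the 8-linkage must be watched. Surplus 9 is washed out with water, and the route is rejoined at 11.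

Further compounds
F1 | step 8 | 5,7-dihydroxy-3-{3-[5,7-dimethoxy-2-(4-methoxyphenyl)-4-oxo-4H-chromen-8-yl]-4-methoxyphenyl}-4H-chromen-4-one | O=c1c(-c2ccc(OC)c(-c3c(OC)cc(OC)c4c(=O)cc(-c5ccc(OC)cc5)oc34)c2)coc2cc(O)cc(O)c12
F2 | step 5 | 5,7-dimethoxy-2-(4-methoxyphenyl)-8-(4,4,5,5-tetramethyl-1,3,2-dioxaborolan-2-yl)-4H-chromen-4-one | COc1cc(OC)c2c(=O)cc(-c3ccc(OC)cc3)oc2c1B1OC(C)(C)C(C)(C)O1
F3 | step 7 | 2-{3-[5,7-dihydroxy-2-(4-hydroxyphenyl)-4-oxo-4H-chromen-8-yl]-4-hydroxyphenyl}acetic acid | O=C(O)Cc1ccc(O)c(-c2c(O)cc(O)c3c(=O)cc(-c4ccc(O)cc4)oc23)c1
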